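**Assumptions:** cis-2,3-dimethylsuccinic anhydride, 3,4-dimethoxyphenylboronic acid (from veratrole) and 5-bromo-2-methoxyphenol (guaiacol-derived) are commercial. The chiral ligand enantiomer is chosen to give keto acid 3 as drawn. The target is 2,3-cis and 3,4-trans by the given SMILES, i.e. (2S,3S,4R).

## Retrosynthetic overview
1. Target ⇒ 6-endo cationic Friedel–Crafts alkylation of a γ-hydroxy aryl ketone (its lactol form) with a veratryl carbinol. This is the only ring-forming step and it sets C4.
2. γ-Hydroxy ketone ⇒ 3-hydroxy-4-methoxyphenyllithium plus 5-veratryl-3,4-dimethyl-γ-butyrolactone.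
3. Lactone ⇐ reduction and lactonization of a veratroyl keto acid.
4. Keto acid ⇐ enantioselective desymmetrizing arylation of meso-2,3-dimethylsuccinic anhydride. This is the key step and it sets both methyl-bearing carbons.

## Route

**Step 1**
Reactants: 1 cis-2,3-dimethylsuccinic anhydride (meso, (3S,4R)); 2 3,4-dimethoxyphenylboronic acid
Product: 3 (2S,3R)-4-(3,4-dimethoxyphenyl)-2,3-dimethyl-4-oxobutanoic acid
Conditions: Pd(OAc)2 (5 mol %), chiral bisphosphine (SEGPHOS-type, 6 mol %), THF, 40 °C, no added base
Reagents that add atoms: none
Why: Proposed new method: chiral Pd(0) inserts into one of the two enantiotopic acyl C–O bonds of the meso anhydride (the enantio-determining event), transmetalation from ArB(OH)2 goes through the carboxylate, and reductive elimination gives the aryl ketone and acid. The closest known reactions are the Pd-catalysed acylative Suzuki coupling of anhydrides and the Rh/Ni desymmetrizing ring-opening of meso anhydrides. The cis (meso-derived) relationship is carried over, and base-free conditions limit epimerization at the α-centres.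

**Step 2**
Reactants: 3
Product: 4 (3S,4R)-5-(3,4-dimethoxyphenyl)-3,4-dimethyldihydrofuran-2(3H)-one, obtained as a C5 epimer mixture
Conditions: NaBH4, EtOH, 0 °C; then 1 M HCl, rt
Reagents that add atoms: none (NaBH4 adds only H)
Why: Borohydride reduces the aryl ketone chemoselectively (the carboxylate is inert) and the γ-hydroxy acid lactonizes on acidification. The C5 configuration is irrelevant because it is ionized in step 4, and C3/C4 are no longer enolizable.

**Step 3**
Reactants: 4; 5 5-bromo-2-methoxyphenol
Product: 6 (2S,3R)-4-(3,4-dimethoxyphenyl)-4-hydroxy-1-(3-hydroxy-4-methoxyphenyl)-2,3-dimethylbutan-1-one (C4 epimeric), in ring-chain equilibrium with its lactol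
Conditions: 5 with n-BuLi (1.0 equiv), then t-BuLi (2.0 equiv), THF, −78 °C; add 4 (0.8 equiv), −78 → −40 °C; aq NH4Cl
Reagents that add atoms: none (the aryl group comes from 5)
Why: Br–Li exchange on the lithium phenoxide gives a meta-lithiophenoxide that adds once to the lactone (organolithium addition to a lactone giving a lactol). The lithium hemiketal does not collapse at low temperature, so there is no double addition; no stereocentre is fixed here.

**Step 4**
Reactants: 6
Product: 7 schisandrone, (2S,3S,4R)-4-(3,4-dimethoxyphenyl)-7-hydroxy-6-methoxy-2,3-dimethyl-3,4-dihydronaphthalen-1(2H)-one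
Conditions: TfOH (10 mol %), HFIP, 25 °C, 0.02 M
Reagents that add atoms: none (net loss of H2O)
Why: Acid ionizes the veratryl carbinol (via the lactol) to a stabilized benzylic cation, and 6-endo intramolecular Friedel–Crafts alkylation occurs para to the phenol OH (ortho to the acyl group). C4 ends up trans to the 3-Me because the transition state places the aryl and 3-Me anti (pseudo-diaxial, relieving peri strain with C5–H). C2 can equilibrate through the enol to the more stable cis-2,3 isomer (2-Me pseudo-equatorial, 3-Me and 4-Ar pseudo-diaxial).

## Consistency check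
- **Skeleton and atoms:** The tetralone ring is C1 (from the lactone carbonyl), C2, C3, C4 (from the ketone carbon of 3) and C4a/C8a from ring A. Ring A carries OMe para to the acyl carbon and OH meta, which gives 6-OMe/7-OH after closure at the carbon para to OH.
- **Formulas:** 3 is C14H18O5, 4 is C14H18O4, 6 is C21H26O6, and 7 is C21H24O5 (6 − H2O).
- **Stereocentres:** C2 and C3 come from the meso anhydride and C4 from the ring closure.
- **Functional groups:** The free phenol and all methyl ethers are untouched in steps 1–4, and the phenol is not protected anywhere.

## Compound list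
1 | cis-2,3-dimethylsuccinic anhydride (meso) | C[C@@H]1C(=O)OC(=O)[C@@H]1C | starting material
2 | 3,4-dimethoxyphenylboronic acid | COc1ccc(B(O)O)cc1OC | starting material
3 | (2S,3R)-4-(3,4-dimethoxyphenyl)-2,3-dimethyl-4-oxobutanoic acid | OC(=O)[C@@H](C)[C@@H](C)C(=O)c1ccc(OC)c(OC)c1 | intermediate
4 | (3S,4R)-5-(3,4-dimethoxyphenyl)-3,4-dimethyldihydrofuran-2(3H)-one (C5 unspecified) | C[C@@H]1C(=O)OC(c2ccc(OC)c(OC)c2)[C@@H]1C | intermediate
5 | 5-bromo-2-methoxyphenol | COc1ccc(Br)cc1O | starting material
6 | (2S,3R)-4-(3,4-dimethoxyphenyl)-4-hydroxy-1-(3-hydroxy-4-methoxyphenyl)-2,3-dimethylbutan-1-one (C4 unspecified) | COc1ccc(cc1O)C(=O)[C@@H](C)[C@@H](C)C(O)c1ccc(OC)c(OC)c1 | intermediate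
7 | schisandrone | COc1cc2c(cc1O)C(=O)[C@@H](C)[C@@H](C)[C@@H]2c1ccc(OC)c(OC)c1 | target

**Total steps:** 4. **Longest linear sequence:** 4.

## Three steps most likely to fail
1. **Step 1 (new Pd desymmetrization):** ee may be low, or the α-centres may epimerize. Fallback: cinchona-catalysed methanolysis of 1 to the hemiester, then acid chloride plus veratrole Friedel–Crafts acylation (AlCl3, −20 °C) to the keto ester. Then continue as in step 2, which gives lactone 4.
2. **Step 4 (cyclization onto an acylated phenol):** the ring may be too deactivated, or the cation may oligomerize. Fallback: reduce the ketone of 6 (NaBH4) to the 1,4-diol and cyclize it with TFA, which is the classical route to aryltetralins onto a non-deactivated ring. Then oxidize the 1-tetralol (Dess–Martin periodinane) to schisandrone.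
3. **Step 3 (dianion addition to a hindered, enolizable lactone):** enolization may dominate over addition. Fallback: open 4 with Me(MeO)NH·AlMe3 to the Weinreb hydroxy-amide, add the Grignard reagent from 2-(benzyloxy)-4-bromo-1-methoxybenzene to give the ketone, then cyclize as in step 4 and debenzylate (H2, Pd/C).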